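The earlier runs and the new flask were computed for an exercise; the scatter is artificial.

Spring carries more solid base than the flask, while electrophile, nucleophile and the last reading time match, so the flask can be laid directly against spring.

| flask | electrophile | nucleophile | solid base | remark | time |
|---|---|---|---|---|---|
| winter | 0.025 M | 3 equiv | 0.30 equiv | run made earlier |  |
| midnight | 0.038 M | 3 equiv | 0.30 equiv | run made earlier |  |
| spring | 0.050 M | 3 equiv | 0.45 equiv | run made earlier |  |
| flask | 0.050 M | 3.00 equiv | 0.300 equiv |  | 10 h |

- winter (time / h: target / %): 2.00: 12.1; 4.00: 21.9; 6.00: 29.3; 8.00: 36.6; 10.0: 41.1
- midnight (time / h: target / %): 2.00: 17.5; 4.00: 30.3; 6.00: 39.5; 8.00: 46.9; 10.0: 52.9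
- spring (time / h: target / %): 0.833: 10.6; 2.50: 25.9; 5.00: 42.0; 8.00: 54.4; 10.0: 60.0

(readings scatter by 0.3 percentage points)

- the target standing at 10 h, as a percentage of the electrophile charged
- concentration of free base in solution at 2.5 h, in percent of saturation
- the change that raises the amount of target at 10 h, in percent of the electrophile charged most ("none" if none brings more than 2 percentage points) (Sunday's / Saturday's / Tuesday's / none)
- amount of target at 10 h, in percent of the electrophile charged, after Tuesday's

- Sunday's: doubling the amount of nucleophile, all else as stated
- Saturday's: doubling the solubility of the solid base, all else as stated
- Tuesday's: doubling the dissolution coefficient of the solid base, all else as stated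

- percent here means electrophile units held: one side product counts as two
- solid base is a solid; its amount is given per volume of the solution
- the earlier runs were read with a standard deviation of 0.3 percentage points
- on the list of suspects stand: solid base <-> free base; electrophile + target -> side product; nucleophile + acid set free <-> protonated nucleophile; electrophile + nucleophile -> acid set free + target; acid set free + free base <-> salt of the base
- at the start none of the solid base is in solution

I assume that the acid set free passes at once onto the nucleophile, so each target costs two nucleophiles, one reacting and one protonated. The second-order rate law then integrates to one dimensionless number, a Damköhler number: N, the rate constant times the electrophile charged times the time. In words, N is the length of the run measured in the reaction's own time. For a target fraction y at 3 equivalents, N = ln[(3 − 2y)/(3(1 − y))].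

The last midnight reading gives an apparent rate constant of 0.837 /M/h, and the last winter reading gives 0.836 /M/h, the same at a different concentration. So the flask has N = 0.418, which reads as 60.9% target. Spring, with the same N, reads 60.0%, lower by 0.90 percentage points, more than the scatter, so one number is nearly enough but not quite. I commit to about 60.0%.

The forecast gives 59.3%, 8% of saturation, Sunday's as best and 60.3% after Tuesday's; it writes: “Doubling the nucleophile doubles the rate”.

The flask gives 59.7%, free base at 25.3% of saturation at 2.5 h, Sunday's as best with a gain of 25 points, and 59.7% after Tuesday's. At 10.0 h the flask holds far more protonated nucleophile, 0.0312 M, than salt of the base, 1.40 × 10⁻⁵ M. For Sunday's, the excess over two nucleophiles per electrophile becomes 4 equivalents, so N counts 4 times over and reads as 86.7%, a reckoned gain of 26 points.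

    solid base ⇌ free base, rate k1*(cs1 - [free base]) while solid is left; crystals form when [free base] > cs1 (solubility = 36.0 mM, k = 0.117 /h)
    electrophile + target → side product (k = 0.273 /M/h)
    nucleophile + acid set free ⇌ protonated nucleophile, settled at all times (K = 12100 /M)
    electrophile + nucleophile → acid set free + target (k = 0.903 /M/h)
    acid set free + free base ⇌ salt of the base, settled at all times (K = 31.8 /M)

A neighbour flask with 0.12 M of electrophile, holding the equivalents, loadings and time, has N = 1.00, which reads as 83.8% target. The computed neighbour stands at 77.3% target, with 10.9% in side product.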